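## Retrosynthetic overview

1. Target 26 ⇒ (desilylation; ring C–CH3 by iron-catalysed coupling of an enol triflate; gem-dimethyl by Me2CuLi addition; Stork–Danheiser transposition) 3-ethoxy-2-alkylcyclohex-2-enone 20. Here ring A (the trimethylcyclohexene; C1 = CMe2, C2–C4 = CH2, C5 = C–CH3, C6 = chain-bearing carbon) carries C1 and C5 at carbonyl level.
2. 20 ⇒ cyclobutenone 16 + vinyllithium. Ring A is closed by a 1,2-addition / 4π ring-opening / 6π-electrocyclization cascade whose ring-closing bond joins C4 (the CH2 allylic to the methyl-bearing alkene carbon) to C3 (the central CH2).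
3. 16 ⇒ B-alkyl Suzuki–Miyaura union of 2-iodo-3-ethoxycyclobutenone 14 with the diene-terminated chromene 12; the chain E-alkene comes from SeO2 oxidation of geranyl acetate.
4. 12 ⇒ pyran ring by intramolecular Pd-catalysed C–O coupling of a Z-styryl tertiary alcohol, whose stereocentre comes from Sharpless epoxidation → epoxy chloride → tertiary propargylic alcohol. Ring order: benzene ring (bought), pyran ring (step 10), four-membered ring (bought), ring A (step 13).
5. Enabling feature: in ring A the tetrasubstituted C5=C6 alkene lies between C1 and C5, which are 1,3-related across C6 and so map onto a 2-alkyl-1,3-dione mono-enol ether. C2–C3–C4 are three unsubstituted, stereochemically silent CH2 groups, so the C3–C4 bond can be made by electrocyclization between a cyclobutenone CH2 and a vinyl terminus.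

Key step: step 13

Remark on the chemistry: 4-bromo-3-iodophenol (8) and 3-ethoxycyclobut-2-en-1-one (13) are taken as purchasable; the single stereocentre is set in step 4 and no later step breaks the C–O bond at that carbon.

Shorthand in names: SC = the (3E)-3-methyl-6-[(2S)-2-methyl-6-(triisopropylsilyloxy)-2H-chromen-2-yl]hex-3-en-1-yl group, attached through carbon 1 of the hexenyl chain.

## Route

Step 1
Reactants: 1 geranyl acetate [(2E)-3,7-dimethylocta-2,6-dien-1-yl acetate]
Product: 2 (2E,6E)-3,7-dimethyl-8-oxoocta-2,6-dien-1-yl acetate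
Conditions: SeO2 (1.1 equiv), 95% EtOH, reflux
Reagents that add atoms: selenium dioxide, O=[Se]=O
Why: Riley allylic oxidation (ene reaction, [2,3]-sigmatropic shift, further oxidation of the allylic alcohol) should attack the electron-richer terminal trisubstituted alkene at its E-methyl group and give the (E)-enal, while the alkene next to the electron-withdrawing allylic acetate is left alone.

Step 2
Reactants: 2 (2E,6E)-3,7-dimethyl-8-oxoocta-2,6-dien-1-yl acetate
Product: 3 (2E,6E)-3,7-dimethylnona-2,6,8-trien-1-yl acetate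
Conditions: Ph3PCH3Br, KN(SiMe3)2, THF, −78 °C to 0 °C
Reagents that add atoms: methylenetriphenylphosphorane, C=P(c1ccccc1)(c1ccccc1)c1ccccc1 (made in the flask from methyltriphenylphosphonium bromide, C[P+](c1ccccc1)(c1ccccc1)c1ccccc1.[Br-], and KN(SiMe3)2)
Why: Wittig methylenation of the aldehyde by the unstabilised ylide should be much faster than attack on the acetate and turns the enal into the terminal 1,3-diene without touching the two E-alkenes.

Step 3
Reactants: 3 (2E,6E)-3,7-dimethylnona-2,6,8-trien-1-yl acetate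
Product: 4 (2E,6E)-3,7-dimethylnona-2,6,8-trien-1-ol
Conditions: K2CO3 (cat.), MeOH, rt
Reagents that add atoms: none
Why: Base-catalysed transesterification (methanolysis of the acetate) should free the allylic alcohol that the next step needs as its directing group.

Step 4
Reactants: 4 (2E,6E)-3,7-dimethylnona-2,6,8-trien-1-ol
Product: 5 [(2S,3S)-3-methyl-3-[(3E)-4-methylhexa-3,5-dien-1-yl]oxiran-2-yl]methanol
Conditions: Ti(OiPr)4 (cat.), L-(+)-diethyl tartrate (cat.), t-BuOOH, 4 Å molecular sieves, CH2Cl2, −20 °C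
Reagents that add atoms: tert-butyl hydroperoxide, CC(C)(C)OO
Why: Sharpless asymmetric epoxidation: the Ti–tartrate complex binds the allylic alcohol, so only the 2,3-alkene is epoxidised, and L-(+)-tartrate delivers oxygen to the face that gives the (2S,3S)-epoxide, which fixes the tertiary C–O stereocentre that becomes C2 of the chromene.

Step 5
Reactants: 5 [(2S,3S)-3-methyl-3-[(3E)-4-methylhexa-3,5-dien-1-yl]oxiran-2-yl]methanol
Product: 6 (2R,3S)-2-(chloromethyl)-3-methyl-3-[(3E)-4-methylhexa-3,5-dien-1-yl]oxirane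
Conditions: PPh3, CCl4, NaHCO3, reflux
Reagents that add atoms: tetrachloromethane, ClC(Cl)(Cl)Cl
Why: Appel chlorination under neutral, buffered conditions should convert the primary alcohol into the chloride without opening the epoxide (the new descriptor at C2 reflects only a change of CIP priorities).

Step 6
Reactants: 6 (2R,3S)-2-(chloromethyl)-3-methyl-3-[(3E)-4-methylhexa-3,5-dien-1-yl]oxirane
Product: 7 (3S,6E)-3,7-dimethylnona-6,8-dien-1-yn-3-ol
Conditions: LiN(iPr)2 (3.5 equiv), THF, −78 °C to −20 °C; then H2O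
Reagents that add atoms: none
Why: Base-induced fragmentation of a 2,3-epoxy chloride to a propargylic alcohol (α-deprotonation, epoxide opening to a chlorovinyl alkoxide, dehydrochlorination, acetylide formation) should give the terminal alkyne, and because the C–O bond at the tertiary carbon is never broken its configuration is retained as (S).

Step 7
Reactants: 8 4-bromo-3-iodophenol
Product: 9 (4-bromo-3-iodophenoxy)triisopropylsilane
Conditions: iPr3SiCl, imidazole, DMF, rt
Reagents that add atoms: chlorotri(propan-2-yl)silane, CC(C)[Si](Cl)(C(C)C)C(C)C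
Why: Standard silylation of the phenol; the bulky triisopropylsilyl ether should survive the organolithium, cuprate and Grignard steps and is removed last by fluoride.

Step 8
Reactants: 7 (3S,6E)-3,7-dimethylnona-6,8-dien-1-yn-3-ol; 9 (4-bromo-3-iodophenoxy)triisopropylsilane
Product: 10 (3S,6E)-1-[2-bromo-5-(triisopropylsilyloxy)phenyl]-3,7-dimethylnona-6,8-dien-1-yn-3-ol
Conditions: PdCl2(PPh3)2 (cat.), CuI (cat.), Et3N, THF, rt
Reagents that add atoms: none
Why: Sonogashira coupling: zerovalent palladium inserts into the C–I bond much faster than into the ortho C–Br bond, so the bromide is kept for step 10 and the free tertiary propargylic alcohol is tolerated.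

Step 9
Reactants: 10 (3S,6E)-1-[2-bromo-5-(triisopropylsilyloxy)phenyl]-3,7-dimethylnona-6,8-dien-1-yn-3-ol
Product: 11 (1Z,3S,6E)-1-[2-bromo-5-(triisopropylsilyloxy)phenyl]-3,7-dimethylnona-1,6,8-trien-3-ol
Conditions: Zn dust activated with Cu(OAc)2 and AgNO3, MeOH/H2O, 40 °C
Reagents that add atoms: none
Why: Cis-semireduction by activated zinc should reduce only the alkyne that is activated by the aryl group and the propargylic hydroxyl, giving the Z-alkene by syn delivery of two hydrogens and leaving the conjugated diene and the aryl bromide untouched.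

Step 10
Reactants: 11 (1Z,3S,6E)-1-[2-bromo-5-(triisopropylsilyloxy)phenyl]-3,7-dimethylnona-1,6,8-trien-3-ol
Product: 12 triisopropyl{[(2S)-2-methyl-2-[(3E)-4-methylhexa-3,5-dien-1-yl]-2H-chromen-6-yl]oxy}silane
Conditions: Pd(OAc)2 (cat.), 2-(di-tert-butylphosphino)-1,1'-binaphthyl (cat.), K3PO4, toluene, 70 °C
Reagents that add atoms: none
Why: Intramolecular Buchwald–Hartwig C–O coupling: the Z-alkene holds the tertiary alkoxide (no β-hydrogen on the carbinol carbon) next to the arylpalladium bromide so that C–O reductive elimination closes the pyran ring, and since the new bond is O–aryl the stereocentre keeps its (S) configuration.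

Step 11
Reactants: 13 3-ethoxycyclobut-2-en-1-one
Product: 14 3-ethoxy-2-iodocyclobut-2-en-1-one
Conditions: N-iodosuccinimide, MeCN, 0 °C to rt, dark
Reagents that add atoms: N-iodosuccinimide, O=C1CCC(=O)N1I
Why: Electrophilic α-iodination of a vinylogous ester, the nucleophilic α-carbon of the β-alkoxy enone being the only reactive alkene position.

Step 12
Reactants: 12 triisopropyl{[(2S)-2-methyl-2-[(3E)-4-methylhexa-3,5-dien-1-yl]-2H-chromen-6-yl]oxy}silane; 14 3-ethoxy-2-iodocyclobut-2-en-1-one
Product: 16 3-ethoxy-2-SC-cyclobut-2-en-1-one, via alkylborane 15 (not isolated)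
Conditions: 9-BBN (as its dimer), THF, 0 °C to rt; then 14, PdCl2(dppf) (cat.), AsPh3 (cat.), aqueous K3PO4, THF, rt
Reagents that add atoms: none
Why: 9-BBN should add anti-Markovnikov to the monosubstituted terminal alkene of the diene only (the trisubstituted alkene and the hindered chromene alkene are far slower), and the primary alkylborane should then undergo B-alkyl Suzuki–Miyaura coupling with the α-iodoenone at room temperature.

Step 13
Reactants: 16 3-ethoxy-2-SC-cyclobut-2-en-1-one
Product: 20 3-ethoxy-2-SC-cyclohex-2-en-1-one, via lithium cyclobutenolate 17 (not isolated), via lithium trienolate 18 (not isolated), via lithium cyclohexadienolate 19 (not isolated)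
Conditions: CH2=CHLi (1.3 equiv, from Sn(CH=CH2)4 and MeLi), THF, −78 °C; warm to rt (to 45 °C if needed); then saturated aqueous NH4Cl
Reagents that add atoms: vinyllithium, [Li]C=C (made in the flask from tetravinylstannane, C=C[Sn](C=C)(C=C)C=C, and methyllithium, [Li]C)
Why: Vinyllithium adds 1,2 to the strained ketone of the vinylogous ester (enolization is blocked because it would create a cyclobutadienolate); on warming, lithium cyclobutenolate 17 undergoes oxyanion-accelerated conrotatory 4π ring opening, the resulting 3-oxido-1,3,5-hexatriene 18 closes by thermal disrotatory 6π electrocyclization that joins the former cyclobutenone CH2 to the vinyl terminus, and α-protonation of the cross-conjugated dienolate 19 on work-up returns the vinylogous ester. The closest known reaction type is the ring expansion of cyclobutenones to cyclohexenones by alkenyllithium addition followed by 4π opening and 6π closure, the anionic relative of cyclobutenone-based benzannulation. Ring A is closed in the 6π (hexatriene to cyclohexadiene) mode while the four-membered ring is opened, so the net change is a two-carbon ring expansion that delivers the C2–C3–C4 methylene run in one operation. No stereocentre is created in ring A because both termini are CH2 groups, the carbinol centre of 17 is formed without control and is erased in the ring opening, and the remote chromene stereocentre is not involved. The step needs the vinyl group and the 1-ethoxyvinyl group cis on the central enolate double bond of 18, and this is secured by torquoselectivity: the oxido substituent rotates outward, which forces the vinyl group inward. It also needs 1,2- rather than 1,4-addition, which the β-ethoxy group and the hard organolithium secure.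

Step 14
Reactants: 20 3-ethoxy-2-SC-cyclohex-2-en-1-one
Product: 22 3-methyl-2-SC-cyclohex-2-en-1-one, via lithium alkoxide 21 (not isolated)
Conditions: MeLi, THF, −78 °C to 0 °C; then 1 M aqueous HCl, 0 °C
Reagents that add atoms: methyllithium, [Li]C; water, O
Why: Stork–Danheiser alkylative carbonyl transposition: MeLi adds 1,2 to the vinylogous ester and acid hydrolysis of the enol ether with loss of water moves the carbonyl to the former ethoxy-bearing carbon, giving the β-methyl enone (the carbinol centre of 21 is uncontrolled and is lost).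

Step 15
Reactants: 22 3-methyl-2-SC-cyclohex-2-en-1-one
Product: 24 3,3-dimethyl-2-SC-cyclohex-1-en-1-yl trifluoromethanesulfonate, via lithium enolate 23 (not isolated)
Conditions: Me2CuLi (from CuI and 2 MeLi), Et2O, −20 °C to 0 °C; then PhNTf2, THF, 0 °C to rt; aqueous NH4Cl
Reagents that add atoms: lithium dimethylcuprate, [Li+].C[Cu-]C (made in the flask from CuI and methyllithium, [Li]C); N-phenylbis(trifluoromethanesulfonimide), O=S(=O)(N(c1ccccc1)S(=O)(=O)C(F)(F)F)C(F)(F)F
Why: Conjugate addition of Me2CuLi to the β-methyl enone should build the quaternary gem-dimethyl carbon and give the enolate regiospecifically toward the chain-bearing carbon, which O-sulfonylation with PhNTf2 fixes as the tetrasubstituted enol triflate.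

Step 16
Reactants: 24 3,3-dimethyl-2-SC-cyclohex-1-en-1-yl trifluoromethanesulfonate
Product: 25 triisopropyl({(2S)-2-methyl-2-[(3E)-4-methyl-6-(2,6,6-trimethylcyclohex-1-en-1-yl)hex-3-en-1-yl]-2H-chromen-6-yl}oxy)silane
Conditions: MeMgBr, Fe(acac)3 (cat.), THF/N-methylpyrrolidone, −20 °C to 0 °C
Reagents that add atoms: methylmagnesium bromide, C[Mg]Br
Why: Iron-catalysed Kumada-type cross-coupling of the alkenyl triflate with MeMgBr should replace the triflate by methyl with the double bond held in place, completing the 2,6,6-trimethylcyclohexenyl ring.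

Step 17
Reactants: 25 triisopropyl({(2S)-2-methyl-2-[(3E)-4-methyl-6-(2,6,6-trimethylcyclohex-1-en-1-yl)hex-3-en-1-yl]-2H-chromen-6-yl}oxy)silane
Product: 26 (2S)-2-methyl-2-[(3E)-4-methyl-6-(2,6,6-trimethylcyclohex-1-en-1-yl)hex-3-en-1-yl]-2H-chromen-6-ol
Conditions: Bu4NF, THF, 0 °C; then H2O
Reagents that add atoms: none
Why: Fluoride cleavage of the aryl silyl ether (Si–F bond formation) under mild, non-acidic conditions should free the phenol without disturbing the chromene or the alkenes.

## Compound list

1 | geranyl acetate, (2E)-3,7-dimethylocta-2,6-dien-1-yl acetate | CC(C)=CCC/C(C)=C/COC(C)=O | starting material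
2 | (2E,6E)-3,7-dimethyl-8-oxoocta-2,6-dien-1-yl acetate | O=C/C(C)=C/CC/C(C)=C/COC(C)=O | intermediate
3 | (2E,6E)-3,7-dimethylnona-2,6,8-trien-1-yl acetate | C=C/C(C)=C/CC/C(C)=C/COC(C)=O | intermediate
4 | (2E,6E)-3,7-dimethylnona-2,6,8-trien-1-ol | C=C/C(C)=C/CC/C(C)=C/CO | intermediate
5 | [(2S,3S)-3-methyl-3-[(3E)-4-methylhexa-3,5-dien-1-yl]oxiran-2-yl]methanol | OC[C@@H]1O[C@@]1(C)CC/C=C(\C)C=C | intermediate
6 | (2R,3S)-2-(chloromethyl)-3-methyl-3-[(3E)-4-methylhexa-3,5-dien-1-yl]oxirane | ClC[C@@H]1O[C@@]1(C)CC/C=C(\C)C=C | intermediate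
7 | (3S,6E)-3,7-dimethylnona-6,8-dien-1-yn-3-ol | C=C/C(C)=C/CC[C@](C)(O)C#C | intermediate
8 | 4-bromo-3-iodophenol | Oc1ccc(Br)c(I)c1 | starting material
9 | (4-bromo-3-iodophenoxy)triisopropylsilane | CC(C)[Si](Oc1ccc(Br)c(I)c1)(C(C)C)C(C)C | intermediate
10 | (3S,6E)-1-[2-bromo-5-(triisopropylsilyloxy)phenyl]-3,7-dimethylnona-6,8-dien-1-yn-3-ol | C=C/C(C)=C/CC[C@](C)(O)C#Cc1cc(O[Si](C(C)C)(C(C)C)C(C)C)ccc1Br | intermediate
11 | (1Z,3S,6E)-1-[2-bromo-5-(triisopropylsilyloxy)phenyl]-3,7-dimethylnona-1,6,8-trien-3-ol | C=C/C(C)=C/CC[C@](C)(O)/C=C\c1cc(O[Si](C(C)C)(C(C)C)C(C)C)ccc1Br | intermediate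
12 | triisopropyl{[(2S)-2-methyl-2-[(3E)-4-methylhexa-3,5-dien-1-yl]-2H-chromen-6-yl]oxy}silane | C=C/C(C)=C/CC[C@@]1(C)C=Cc2cc(O[Si](C(C)C)(C(C)C)C(C)C)ccc2O1 | intermediate
13 | 3-ethoxycyclobut-2-en-1-one | CCOC1=CC(=O)C1 | starting material
14 | 3-ethoxy-2-iodocyclobut-2-en-1-one | CCOC1=C(I)C(=O)C1 | intermediate
15 | 9-SC-9-borabicyclo[3.3.1]nonane (alkylborane, not isolated) | B1(CC/C(C)=C/CC[C@@]2(C)C=Cc3cc(O[Si](C(C)C)(C(C)C)C(C)C)ccc3O2)C2CCCC1CCC2 | intermediate
16 | 3-ethoxy-2-SC-cyclobut-2-en-1-one | CCOC1=C(CC/C(C)=C/CC[C@@]2(C)C=Cc3cc(O[Si](C(C)C)(C(C)C)C(C)C)ccc3O2)C(=O)C1 | intermediate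
17 | lithium 3-ethoxy-1-ethenyl-2-SC-cyclobut-2-en-1-olate (both configurations at the carbinol carbon, not isolated) | CCOC1=C(CC/C(C)=C/CC[C@@]2(C)C=Cc3cc(O[Si](C(C)C)(C(C)C)C(C)C)ccc3O2)C([O-])(C=C)C1.[Li+] | intermediate
18 | lithium (3E)-5-ethoxy-4-SC-hexa-1,3,5-trien-3-olate (vinyl and 1-ethoxyvinyl groups cis on the central double bond, not isolated) | C=C/C([O-])=C(/CC/C(C)=C/CC[C@@]1(C)C=Cc2cc(O[Si](C(C)C)(C(C)C)C(C)C)ccc2O1)C(OCC)=C.[Li+] | intermediate
19 | lithium 5-ethoxy-6-SC-cyclohexa-1,5-dien-1-olate (not isolated) | CCOC1=C(CC/C(C)=C/CC[C@@]2(C)C=Cc3cc(O[Si](C(C)C)(C(C)C)C(C)C)ccc3O2)C([O-])=CCC1.[Li+] | intermediate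
20 | 3-ethoxy-2-SC-cyclohex-2-en-1-one | CCOC1=C(CC/C(C)=C/CC[C@@]2(C)C=Cc3cc(O[Si](C(C)C)(C(C)C)C(C)C)ccc3O2)C(=O)CCC1 | intermediate
21 | lithium 3-ethoxy-1-methyl-2-SC-cyclohex-2-en-1-olate (both configurations at the carbinol carbon, not isolated) | CCOC1=C(CC/C(C)=C/CC[C@@]2(C)C=Cc3cc(O[Si](C(C)C)(C(C)C)C(C)C)ccc3O2)C(C)([O-])CCC1.[Li+] | intermediate
22 | 3-methyl-2-SC-cyclohex-2-en-1-one | CC1=C(CC/C(C)=C/CC[C@@]2(C)C=Cc3cc(O[Si](C(C)C)(C(C)C)C(C)C)ccc3O2)C(=O)CCC1 | intermediate
23 | lithium 3,3-dimethyl-2-SC-cyclohex-1-en-1-olate (not isolated) | [Li+].[O-]C1=C(CC/C(C)=C/CC[C@@]2(C)C=Cc3cc(O[Si](C(C)C)(C(C)C)C(C)C)ccc3O2)C(C)(C)CCC1 | intermediate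
24 | 3,3-dimethyl-2-SC-cyclohex-1-en-1-yl trifluoromethanesulfonate | O=S(=O)(OC1=C(CC/C(C)=C/CC[C@@]2(C)C=Cc3cc(O[Si](C(C)C)(C(C)C)C(C)C)ccc3O2)C(C)(C)CCC1)C(F)(F)F | intermediate
25 | triisopropyl({(2S)-2-methyl-2-[(3E)-4-methyl-6-(2,6,6-trimethylcyclohex-1-en-1-yl)hex-3-en-1-yl]-2H-chromen-6-yl}oxy)silane | CC1=C(CC/C(C)=C/CC[C@@]2(C)C=Cc3cc(O[Si](C(C)C)(C(C)C)C(C)C)ccc3O2)C(C)(C)CCC1 | intermediate
26 | (2S)-2-methyl-2-[(3E)-4-methyl-6-(2,6,6-trimethylcyclohex-1-en-1-yl)hex-3-en-1-yl]-2H-chromen-6-ol | CC1=C(CC/C(C)=C/CC[C@@]2(C)C=Cc3cc(O)ccc3O2)C(C)(C)CCC1 | target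

## Step count and risks

Total steps: 17. Longest linear sequence: 15 steps (1 → 26 through steps 1–6, 8–10 and 12–17); steps 7 and 11 are side branches.

Steps most likely to fail:

1. Step 12 (hydroboration / B-alkyl Suzuki–Miyaura coupling). What may go wrong: ring opening of the strained iodo-vinylogous ester by aqueous base or by palladium insertion may outrun transmetalation, or hydroboration of the diene may not stay on the terminal alkene. The fallback builds the four-membered ring on the chain by cycloaddition instead of coupling a preformed ring. It sets out from 15: oxidation with NaBO3·4H2O (THF/H2O) should give (3E)-3-methyl-6-[(2S)-2-methyl-6-(triisopropylsilyloxy)-2H-chromen-2-yl]hex-3-en-1-ol F1. I2, PPh3 and imidazole should give {[(2S)-2-[(3E)-6-iodo-4-methylhex-3-en-1-yl]-2-methyl-2H-chromen-6-yl]oxy}triisopropylsilane F2. Alkylation of LiC≡COEt (from ethoxyacetylene and n-BuLi, THF/DMPU) with F2 should give {[(2S)-2-[(3E)-8-ethoxy-4-methyloct-3-en-7-yn-1-yl]-2-methyl-2H-chromen-6-yl]oxy}triisopropylsilane F3. A [2+2] cycloaddition of F3 with ketene, generated in situ from acetyl chloride and Et3N, should join the ketene carbonyl carbon to the alkyl-bearing alkyne carbon and come back to the route at 16.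

2. Step 13 (key step). What may go wrong: after ring opening the open-chain trienolate may fail to electrocyclize at a temperature it survives and be protonated as an acyclic ketone on quench, or the alkoxide may fragment before it opens. The fallback leaves the one-pot anionic manifold for a neutral, stepwise pericyclic sequence on an isolated silyl ether. It sets out from 16: addition of CH2=CHLi at −78 °C and O-silylation with Me3SiCl before warming should give [(3-ethoxy-1-ethenyl-2-SC-cyclobut-2-en-1-yl)oxy]trimethylsilane F4. Heating F4 in toluene (80–110 °C) should open the cyclobutene with the silyloxy group rotating outward to {[(3E)-5-ethoxy-4-SC-hexa-1,3,5-trien-3-yl]oxy}trimethylsilane F5, which should close in the same pot to [(5-ethoxy-6-SC-cyclohexa-1,5-dien-1-yl)oxy]trimethylsilane F6. Brief treatment of F6 with dilute aqueous citric acid in THF should cleave only the trimethylsilyl enol ether and come back to the route at 20.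

3. Step 10 (palladium-catalysed ring closure). What may go wrong: β-carbon elimination or ionization at the tertiary allylic palladium alkoxide, protodebromination, or loss of the aryl silyl ether under the basic conditions may outrun C–O reductive elimination. The fallback makes the aryl–oxygen bond first, intermolecularly and without a transition metal, and then closes the pyran ring at carbon. It sets out from 7 and bypasses 8–11. Commercial 4-iodophenol is silylated (iPr3SiCl, imidazole) to (4-iodophenoxy)triisopropylsilane F7. Oxidation of F7 with mCPBA and TsOH·H2O followed by 1,3,5-trimethoxybenzene should give [4-(triisopropylsilyloxy)phenyl](2,4,6-trimethoxyphenyl)iodonium 4-methylbenzenesulfonate F8. The sodium alkoxide of 7 (NaH, toluene) should be O-arylated by F8 with retention to give triisopropyl(4-{[(3S,6E)-3,7-dimethylnona-6,8-dien-1-yn-3-yl]oxy}phenoxy)silane F9. Cationic gold catalysis (Ph3PAuNTf2, CH2Cl2, rt) should then effect 6-endo hydroarylation of the aryl propargyl ether F9, ortho to the ether oxygen and without touching the C–O bond of the stereocentre, and come back to the route at 12.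

## Further compounds

F1 | step 12 | (3E)-3-methyl-6-[(2S)-2-methyl-6-(triisopropylsilyloxy)-2H-chromen-2-yl]hex-3-en-1-ol | OCC/C(C)=C/CC[C@@]1(C)C=Cc2cc(O[Si](C(C)C)(C(C)C)C(C)C)ccc2O1
F2 | step 12 | {[(2S)-2-[(3E)-6-iodo-4-methylhex-3-en-1-yl]-2-methyl-2H-chromen-6-yl]oxy}triisopropylsilane | ICC/C(C)=C/CC[C@@]1(C)C=Cc2cc(O[Si](C(C)C)(C(C)C)C(C)C)ccc2O1
F3 | step 12 | {[(2S)-2-[(3E)-8-ethoxy-4-methyloct-3-en-7-yn-1-yl]-2-methyl-2H-chromen-6-yl]oxy}triisopropylsilane | CCOC#CCC/C(C)=C/CC[C@@]1(C)C=Cc2cc(O[Si](C(C)C)(C(C)C)C(C)C)ccc2O1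
F4 | step 13 | [(3-ethoxy-1-ethenyl-2-SC-cyclobut-2-en-1-yl)oxy]trimethylsilane (both configurations at the carbinol carbon) | CCOC1=C(CC/C(C)=C/CC[C@@]2(C)C=Cc3cc(O[Si](C(C)C)(C(C)C)C(C)C)ccc3O2)C(O[Si](C)(C)C)(C=C)C1
F5 | step 13 | {[(3E)-5-ethoxy-4-SC-hexa-1,3,5-trien-3-yl]oxy}trimethylsilane | C=C/C(O[Si](C)(C)C)=C(/CC/C(C)=C/CC[C@@]1(C)C=Cc2cc(O[Si](C(C)C)(C(C)C)C(C)C)ccc2O1)C(OCC)=C
F6 | step 13 | [(5-ethoxy-6-SC-cyclohexa-1,5-dien-1-yl)oxy]trimethylsilane | CCOC1=C(CC/C(C)=C/CC[C@@]2(C)C=Cc3cc(O[Si](C(C)C)(C(C)C)C(C)C)ccc3O2)C(O[Si](C)(C)C)=CCC1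
F7 | step 10 | (4-iodophenoxy)triisopropylsilane | CC(C)[Si](Oc1ccc(I)cc1)(C(C)C)C(C)C
F8 | step 10 | [4-(triisopropylsilyloxy)phenyl](2,4,6-trimethoxyphenyl)iodonium 4-methylbenzenesulfonate | COc1cc(OC)c([I+]c2ccc(O[Si](C(C)C)(C(C)C)C(C)C)cc2)c(OC)c1.Cc1ccc(S(=O)(=O)[O-])cc1
F9 | step 10 | triisopropyl(4-{[(3S,6E)-3,7-dimethylnona-6,8-dien-1-yn-3-yl]oxy}phenoxy)silane | C=C/C(C)=C/CC[C@](C)(Oc1ccc(O[Si](C(C)C)(C(C)C)C(C)C)cc1)C#C
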